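The route rests on the C7–H bond. The target is disconnected to a racemic α‑aryloxy‑β‑keto ester in which C7 is an aryl ketone on the guaiacyl ring and C9 is an ethyl ester. C8 carries O4' of the syringyl‑type ring and lies between C7 and C9, so its C–H is doubly activated and epimerises freely. A single asymmetric transfer hydrogenation with dynamic kinetic resolution should therefore set C7 and C8 together as the threo pair. The precursor is built from vanillin, ethyl diazoacetate and sinapic acid by C7–C8 aldol‑type addition and C8–O4' carbene O–H insertion. One hydride reduction then releases both primary alcohols and the phenol.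

Key step: step 5

Assumption: lignan numbering is used (C7 = benzylic carbinol carbon on the guaiacyl ring, C8 = carbon bearing O4', C9 = primary carbinol carbon, primed locants for the sinapyl unit); the target is (7R,8R), the threo isomer.

Step 1
Reactants: 1 vanillin
Product: 2 4-formyl-2-methoxyphenyl pivalate (O‑pivaloylvanillin)
Conditions: PivCl, Et3N, DMAP (cat.), CH2Cl2, 0 °C to rt
Reagents that add atoms: pivaloyl chloride, CC(C)(C)C(Cl)=O
Why: DMAP‑catalysed O‑acylation of the phenol (nucleophilic acyl substitution) masks the acidic O–H that would quench the later carbene and lowers the donor strength of the guaiacyl ring.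

Step 2
Reactants: 2 4-formyl-2-methoxyphenyl pivalate; 3 ethyl diazoacetate
Product: 5 ethyl 2-diazo-3-[3-methoxy-4-(pivaloyloxy)phenyl]-3-oxopropanoate, via racemic α‑diazo‑β‑hydroxy ester 4 (not isolated)
Conditions: DBU (20 mol%), DMSO, rt; then IBX, DMSO, rt (one pot)
Reagents that add atoms: none
Why: DBU‑catalysed aldol‑type addition of the diazoacetate carbon to the aldehyde forms C7–C8, and the pentavalent iodine oxidant IBX then converts the secondary carbinol into the ketone in the same flask, the diazo group and the hindered aryl pivalate being stable to both stages.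

Step 3
Reactants: 6 sinapic acid
Product: 7 methyl (E)-sinapate [methyl (E)-3-(4-hydroxy-3,5-dimethoxyphenyl)prop-2-enoate]
Conditions: MeOH, H2SO4 (cat.), reflux
Reagents that add atoms: methanol, CO
Why: Fischer esterification, which leaves the phenol and the E alkene untouched.

Step 4
Reactants: 5 ethyl 2-diazo-3-[3-methoxy-4-(pivaloyloxy)phenyl]-3-oxopropanoate; 7 methyl (E)-sinapate
Product: 8 racemic ethyl 2-{2,6-dimethoxy-4-[(E)-3-methoxy-3-oxoprop-1-en-1-yl]phenoxy}-3-[3-methoxy-4-(pivaloyloxy)phenyl]-3-oxopropanoate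
Conditions: Rh2(OAc)4 (2 mol%), PhMe, 80 °C, slow addition of 5 to 7 (1.2 equiv)
Reagents that add atoms: none
Why: Rhodium‑carbene O–H insertion, in which loss of N2 gives an electrophilic acceptor/acceptor carbene that the phenol oxygen captures as an oxonium ylide before proton transfer forms C8–O4'; the electron‑poor cinnamate alkene is a poor cyclopropanation partner and slow addition should limit carbene dimerisation.

Step 5
Reactants: 8 racemic α‑aryloxy‑β‑keto ester
Product: 9 ethyl (2S,3R)-2-{2,6-dimethoxy-4-[(E)-3-methoxy-3-oxoprop-1-en-1-yl]phenoxy}-3-hydroxy-3-[3-methoxy-4-(pivaloyloxy)phenyl]propanoate (threo)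
Conditions: RuCl[(S,S)-TsDPEN](p-cymene) (2 mol%), HCO2H/Et3N (5:2), CH2Cl2, 30 °C
Reagents that add atoms: none
Why: Formate converts the Ru amido complex into the Ru–H/N–H species (CO2 lost), which passes hydride to C7 and a proton to the carbonyl oxygen through an outer‑sphere six‑membered transition state, while the amine/formate medium keeps the two C8 epimers of 8 in rapid equilibrium through the enol of the ketone–ester. The reaction type is the Noyori–Ikariya asymmetric transfer hydrogenation run as a dynamic kinetic resolution, known to give syn α‑alkoxy‑β‑hydroxy esters from α‑alkoxy‑β‑keto esters; no ring is closed. C7 is controlled by the catalyst: with the (S,S)‑diamine the CH–π contact between the η6‑cymene and the guaiacyl ring should direct hydride to the Si face of the ketone and give the 3R (= 7R) carbinol, an assignment taken from the aryl ketone model that is to be confirmed on the first run, the (R,R)‑complex being used if the sense proves opposite. C8 is controlled by the rate difference between the epimers: only the epimer leading to the syn (threo) alcohol is expected to be reduced quickly, so the racemate should funnel into (2S,3R)‑9, and C8 stops epimerising once the ketone has gone. The step needs face selectivity at C7, discrimination between the C8 epimers and enolisation faster than reduction; the doubly activated C8–H, the aryl ketone and the electron‑poor pivalate‑bearing ring are expected to secure these, and the cinnamate alkene, both esters and the pivalate should be inert to the Ru hydride.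

Step 6
Reactants: 9 ethyl (2S,3R)-threo ester
Product: 10 (1R,2R)-1-(4-hydroxy-3-methoxyphenyl)-2-{4-[(E)-3-hydroxyprop-1-en-1-yl]-2,6-dimethoxyphenoxy}propane-1,3-diol [(7R,8R)-threo-guaiacylglycerol 8‑O‑4' sinapyl alcohol ether]
Conditions: iBu2AlH (DIBAL-H, 10 equiv), CH2Cl2/PhMe, −78 to 0 °C; then aq. KNaC4H4O6 (Rochelle salt)
Reagents that add atoms: none
Why: DIBAL‑H hydride reduction takes the C9 ester and the cinnamate ester to the primary and allylic alcohols by 1,2‑addition without conjugate reduction and cleaves the aryl pivalate reductively in the same flask, while the low temperature and neutral tartrate work‑up should leave C7 and C8 untouched.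

Compound list
1 | vanillin | COc1cc(C=O)ccc1O | starting material
2 | 4-formyl-2-methoxyphenyl pivalate | COc1cc(C=O)ccc1OC(=O)C(C)(C)C | intermediate
3 | ethyl diazoacetate | CCOC(=O)C=[N+]=[N-] | starting material
4 | racemic ethyl 2-diazo-3-hydroxy-3-[3-methoxy-4-(pivaloyloxy)phenyl]propanoate (formed in the flask in step 2) | CCOC(=O)C(=[N+]=[N-])C(O)c1ccc(OC(=O)C(C)(C)C)c(OC)c1 | intermediate
5 | ethyl 2-diazo-3-[3-methoxy-4-(pivaloyloxy)phenyl]-3-oxopropanoate | CCOC(=O)C(=[N+]=[N-])C(=O)c1ccc(OC(=O)C(C)(C)C)c(OC)c1 | intermediate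
6 | sinapic acid | COc1cc(/C=C/C(=O)O)cc(OC)c1O | starting material
7 | methyl (E)-sinapate | COc1cc(/C=C/C(=O)OC)cc(OC)c1O | intermediate
8 | racemic ethyl 2-{2,6-dimethoxy-4-[(E)-3-methoxy-3-oxoprop-1-en-1-yl]phenoxy}-3-[3-methoxy-4-(pivaloyloxy)phenyl]-3-oxopropanoate | CCOC(=O)C(Oc1c(OC)cc(/C=C/C(=O)OC)cc1OC)C(=O)c1ccc(OC(=O)C(C)(C)C)c(OC)c1 | intermediate
9 | ethyl (2S,3R)-2-{2,6-dimethoxy-4-[(E)-3-methoxy-3-oxoprop-1-en-1-yl]phenoxy}-3-hydroxy-3-[3-methoxy-4-(pivaloyloxy)phenyl]propanoate | COc1cc([C@@H](O)[C@@H](C(=O)OCC)Oc2c(OC)cc(/C=C/C(=O)OC)cc2OC)ccc1OC(=O)C(C)(C)C | intermediate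
10 | (1R,2R)-1-(4-hydroxy-3-methoxyphenyl)-2-{4-[(E)-3-hydroxyprop-1-en-1-yl]-2,6-dimethoxyphenoxy}propane-1,3-diol | COc1cc([C@@H](O)[C@@H](CO)Oc2c(OC)cc(/C=C/CO)cc2OC)ccc1O | target

Total step count: 6. Longest linear sequence: 5 steps (steps 1, 2, 4, 5, 6); step 3 is a one‑step side branch.

Steps most likely to fail

1. Step 5. Enolisation at C8 may be slowed by the bulky 2,6‑dimethoxyaryloxy group so that reduction outruns epimerisation, or the catalyst may distinguish the C8 epimers or the ketone faces poorly, eroding the threo and enantiomeric purity. The fallback sets both centres by an auxiliary‑controlled aldol instead and sets out from 7 and 2. Methyl sinapate 7 would be O‑alkylated with commercial (S)-4-benzyl-3-(chloroacetyl)oxazolidin-2-one (K2CO3, NaI cat., acetone, reflux) to give (S)-4-benzyl-3-{[2,6-dimethoxy-4-((E)-3-methoxy-3-oxoprop-1-en-1-yl)phenoxy]acetyl}oxazolidin-2-one F1. Its Z boron enolate (Bu2BOTf, iPr2NEt, CH2Cl2, −78 °C) would add to aldehyde 2 through a Zimmerman–Traxler chair, opposite the benzyl group, to give the Evans syn aldol adduct, the (2S,3R)-2-aryloxy-3-hydroxy-3-arylpropanoyl oxazolidinone F2 (buffered H2O2 work‑up). NaBH4 in THF/H2O at 0 °C would cleave the auxiliary reductively to give methyl (E)-3-[4-{[(1R,2R)-1,3-dihydroxy-1-(3-methoxy-4-pivaloyloxyphenyl)propan-2-yl]oxy}-3,5-dimethoxyphenyl]prop-2-enoate F3. DIBAL‑H under the conditions of step 6 would then reduce the cinnamate and cleave the pivalate, coming back to the route at 10.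

2. Step 4. The carbene may be diverted into dimerisation, Wolff rearrangement, insertion into adventitious water or attack on the cinnamate alkene before the hindered phenol O–H captures it. The fallback forms C8–O4' by substitution and sets out from 4, isolated by leaving out the IBX stage of step 2. Rh2(OAc)4 (1 mol%, CH2Cl2, rt) would convert 4 by 1,2‑hydride shift of the carbene into the β‑keto ester ethyl 3-[3-methoxy-4-(pivaloyloxy)phenyl]-3-oxopropanoate F4. SO2Cl2 (CH2Cl2, 0 °C) would chlorinate the active methylene to give racemic ethyl 2-chloro-3-[3-methoxy-4-(pivaloyloxy)phenyl]-3-oxopropanoate F5. Displacement of chloride by the phenoxide of 7 (K2CO3, acetone, rt to reflux) would come back to the route at 8.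

3. Step 6. The aluminium alkoxide of the β‑hydroxy ester may fragment by retro‑aldol before the ester is reduced, or C7 may ionise once the para‑phenoxide is unmasked, with loss of the threo configuration. The fallback masks C7–OH before the reduction and sets out from 9. TBSOTf and 2,6‑lutidine (CH2Cl2, −78 °C) would give the C7 silyl ether, ethyl (2S,3R)-3-(tert-butyldimethylsilyloxy)-2-aryloxy-3-arylpropanoate F6. DIBAL‑H (CH2Cl2, −78 to 0 °C) would then give the C7‑O‑TBS ether of the target F7. Bu4NF buffered with AcOH (THF, 0 °C) would remove the silyl group and come back to the route at 10.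

Further compounds
F1 | step 5 | (S)-4-benzyl-3-{[2,6-dimethoxy-4-((E)-3-methoxy-3-oxoprop-1-en-1-yl)phenoxy]acetyl}oxazolidin-2-one | O=C(COc1c(OC)cc(/C=C/C(=O)OC)cc1OC)N2[C@@H](Cc3ccccc3)COC2=O
F2 | step 5 | (S)-4-benzyl-3-[(2S,3R)-2-{2,6-dimethoxy-4-[(E)-3-methoxy-3-oxoprop-1-en-1-yl]phenoxy}-3-hydroxy-3-(3-methoxy-4-pivaloyloxyphenyl)propanoyl]oxazolidin-2-one | COc1cc([C@@H](O)[C@@H](C(=O)N3[C@@H](Cc4ccccc4)COC3=O)Oc2c(OC)cc(/C=C/C(=O)OC)cc2OC)ccc1OC(=O)C(C)(C)C
F3 | step 5 | methyl (E)-3-[4-{[(1R,2R)-1,3-dihydroxy-1-(3-methoxy-4-pivaloyloxyphenyl)propan-2-yl]oxy}-3,5-dimethoxyphenyl]prop-2-enoate | COc1cc([C@@H](O)[C@@H](CO)Oc2c(OC)cc(/C=C/C(=O)OC)cc2OC)ccc1OC(=O)C(C)(C)C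
F4 | step 4 | ethyl 3-[3-methoxy-4-(pivaloyloxy)phenyl]-3-oxopropanoate | CCOC(=O)CC(=O)c1ccc(OC(=O)C(C)(C)C)c(OC)c1
F5 | step 4 | racemic ethyl 2-chloro-3-[3-methoxy-4-(pivaloyloxy)phenyl]-3-oxopropanoate | CCOC(=O)C(Cl)C(=O)c1ccc(OC(=O)C(C)(C)C)c(OC)c1
F6 | step 6 | ethyl (2S,3R)-3-(tert-butyldimethylsilyloxy)-2-{2,6-dimethoxy-4-[(E)-3-methoxy-3-oxoprop-1-en-1-yl]phenoxy}-3-[3-methoxy-4-(pivaloyloxy)phenyl]propanoate | COc1cc([C@@H](O[Si](C)(C)C(C)(C)C)[C@@H](C(=O)OCC)Oc2c(OC)cc(/C=C/C(=O)OC)cc2OC)ccc1OC(=O)C(C)(C)C
F7 | step 6 | (2R,3R)-3-(tert-butyldimethylsilyloxy)-3-(4-hydroxy-3-methoxyphenyl)-2-{4-[(E)-3-hydroxyprop-1-en-1-yl]-2,6-dimethoxyphenoxy}propan-1-ol | COc1cc([C@@H](O[Si](C)(C)C(C)(C)C)[C@@H](CO)Oc2c(OC)cc(/C=C/CO)cc2OC)ccc1O
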